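**Retrosynthetic overview**
1. The route rests on the oxolane ring: its O1–C2 bond and the hydroxyl on the exocyclic quaternary carbon bonded to C2 are vicinal C–O bonds. They are taken as the two ends of one cis-trisubstituted epoxide, opened at its CH carbon (5-exo) by the hydroxyl that becomes O1. C3 with its methyl comes from (S)-2-methylbutane-1,4-diol.
2. Side chain: the benzyloxymethyl group on the carbinol is turned into the aldehyde, the E-iodoalkene (Takai) and the E-enyne 18 (Sonogashira).
3. Ring B: vinylogous triflate 36 comes from δ-lactone 30 by an intramolecular Claisen condensation (C5–C6 bond) that frees the C1 hydroxymethyl. C8a is set by a Sharpless epoxide opened with a vinyl Grignard reagent under copper catalysis; the C7/C8 cis-diol is set by dihydroxylation of the lactone anti to its side chain.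
4. Union: Sonogashira coupling (C4–C4a) of 18 with 36, then ring A (pyran) by 6-endo-dig closure of O2–C3.
5. Ring order: oxolane (step 8), ring B (step 24), ring A (step 30).

Key step: step 8

Remark: ring-B and ring-A atoms carry the isochromene numbers of the target (C1, O2, C3, C4, C4a, C5–C8, C8a) in all intermediates. Diones 31 and 33 are drawn as diketones and 34 as one enol tautomer. But-2-en-1-ol 19 is taken as the pure E isomer.

**Oxolane fragment**

Step 1
Reactants: 1 (2S)-2-methylbutane-1,4-diol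
Product: 2 (2S)-4-[(tert-butyldiphenylsilyl)oxy]-2-methylbutan-1-ol
Conditions: tBuPh2SiCl (0.9 equiv), imidazole, CH2Cl2, −40 → 0 °C
Reagents that add atoms: tert-butyl(chloro)diphenylsilane, CC(C)(C)[Si](Cl)(c1ccccc1)c1ccccc1
Why: Silyl ether formation in which the bulky chlorosilane should react faster at the unbranched C4 hydroxyl than at the β-branched C1 hydroxyl, the minor regioisomer and the bis-ether being removed by chromatography.

Step 2
Reactants: 2 (2S)-4-[(tert-butyldiphenylsilyl)oxy]-2-methylbutan-1-ol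
Product: 3 (2S)-4-[(tert-butyldiphenylsilyl)oxy]-2-methylbutanal
Conditions: Dess–Martin periodinane, CH2Cl2, 0 °C → rt; used at once
Reagents that add atoms: none
Why: Dess–Martin oxidation is non-basic, so the α-stereocentre should survive if the aldehyde is carried on without storage.

Step 3
Reactants: 3 (2S)-4-[(tert-butyldiphenylsilyl)oxy]-2-methylbutanal; 4 ethyl 2-[bis(2,2,2-trifluoroethoxy)phosphoryl]propanoate
Product: 5 ethyl (2Z,4S)-6-[(tert-butyldiphenylsilyl)oxy]-2,4-dimethylhex-2-enoate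
Conditions: KN(SiMe3)2, 18-crown-6, THF, −78 °C
Reagents that add atoms: none
Why: Still–Gennari variant of the Horner–Wadsworth–Emmons olefination, in which the electron-poor trifluoroethyl phosphonate eliminates from the kinetic adduct and should give the Z-2-methyl enoate, whereas a plain triethyl phosphonopropionate would give the E isomer and, after the later steps, the wrong C2 epimer of the oxolane.

Step 4
Reactants: 5 ethyl (2Z,4S)-6-[(tert-butyldiphenylsilyl)oxy]-2,4-dimethylhex-2-enoate
Product: 6 (2Z,4S)-6-[(tert-butyldiphenylsilyl)oxy]-2,4-dimethylhex-2-en-1-ol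
Conditions: iBu2AlH (2.5 equiv), CH2Cl2, −78 °C; Rochelle salt work-up
Reagents that add atoms: none
Why: Hydride reduction of the conjugated ester to the allylic alcohol, which leaves the alkene geometry, the silyl ether and the stereocentre untouched.

Step 5
Reactants: 6 (2Z,4S)-6-[(tert-butyldiphenylsilyl)oxy]-2,4-dimethylhex-2-en-1-ol
Product: 7 [(2R,3S)-3-[(2S)-4-[(tert-butyldiphenylsilyl)oxy]butan-2-yl]-2-methyloxiran-2-yl]methanol
Conditions: Ti(OiPr)4 (20 mol %), diethyl D-(−)-tartrate (24 mol %), tBuOOH, 4 Å molecular sieves, CH2Cl2, −20 °C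
Reagents that add atoms: tert-butyl hydroperoxide, CC(C)(C)OO
Why: Katsuki–Sharpless asymmetric epoxidation, in which the titanium D-(−)-tartrate complex adds oxygen to the face opposite to that used by L-(+)-tartrate (which gives 2S epoxides), so both epoxide carbons are set as (2R,3S) under reagent control against only a small bias from the CH3/CH2CH2OSi centre.

Step 6
Reactants: 7 [(2R,3S)-3-[(2S)-4-[(tert-butyldiphenylsilyl)oxy]butan-2-yl]-2-methyloxiran-2-yl]methanol
Product: 8 tert-butyl{[(3S)-3-[(2S,3R)-3-[(benzyloxy)methyl]-3-methyloxiran-2-yl]butyl]oxy}diphenylsilane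
Conditions: NaH, BnBr, Bu4NI (cat.), THF, 0 °C → rt
Reagents that add atoms: benzyl bromide, BrCc1ccccc1
Why: Williamson ether synthesis, in which O-alkylation of the alkoxide should outrun a Payne rearrangement because that would require attack on the quaternary epoxide carbon.

Step 7
Reactants: 8 tert-butyl{[(3S)-3-[(2S,3R)-3-[(benzyloxy)methyl]-3-methyloxiran-2-yl]butyl]oxy}diphenylsilane
Product: 9 (3S)-3-[(2S,3R)-3-[(benzyloxy)methyl]-3-methyloxiran-2-yl]butan-1-ol
Conditions: Bu4NF, AcOH (1:1), THF, 0 °C → rt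
Reagents that add atoms: none
Why: Fluoride cleavage of the Si–O bond, with acetic acid keeping the freed hydroxyl protonated so that 9 can be isolated before ring closure.

Step 8
Reactants: 9 (3S)-3-[(2S,3R)-3-[(benzyloxy)methyl]-3-methyloxiran-2-yl]butan-1-ol
Product: 10 (2R)-1-(benzyloxy)-2-[(2R,3S)-3-methyloxolan-2-yl]propan-2-ol
Conditions: (+)-camphor-10-sulfonic acid (10 mol %), CH2Cl2, 0 °C → rt
Reagents that add atoms: none
Why: The acid activates the epoxide oxygen and the primary hydroxyl of the butanol chain attacks the secondary epoxide carbon from the rear in an SN2-like opening, forming the ring O–C2 bond while the epoxide oxygen stays on the quaternary carbon as the tertiary hydroxyl. The closest known reaction type is the acid-catalysed cyclisation of 4,5-epoxy alcohols to 2-(1-hydroxyalkyl)oxolanes. The oxolane closes in the 5-exo-tet mode. C2 of the oxolane is set by inversion at the epoxide CH carbon and the carbinol centre by retention at the untouched quaternary carbon, so both are controlled by the tartrate-directed epoxidation of step 5 and the Z geometry of step 3, while C3 is carried unchanged from 1. The step needs regioselectivity for the secondary carbon over 6-endo attack at the tertiary carbon, which the five-membered transition state and the inductively withdrawing benzyloxymethyl group on the tertiary carbon should secure, and stereospecificity, which the backside opening secures.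

Step 9
Reactants: 10 (2R)-1-(benzyloxy)-2-[(2R,3S)-3-methyloxolan-2-yl]propan-2-ol
Product: 11 {[(2R)-1-(benzyloxy)-2-[(2R,3S)-3-methyloxolan-2-yl]propan-2-yl]oxy}triethylsilane
Conditions: Et3SiOTf, 2,6-lutidine, CH2Cl2, −78 → 0 °C
Reagents that add atoms: triethylsilyl trifluoromethanesulfonate, CC[Si](CC)(CC)OS(=O)(=O)C(F)(F)F
Why: Silylation with a silyl triflate is strong enough for the hindered tertiary alcohol, which is masked for the organochromium step.

Step 10
Reactants: 11 {[(2R)-1-(benzyloxy)-2-[(2R,3S)-3-methyloxolan-2-yl]propan-2-yl]oxy}triethylsilane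
Product: 12 (2R)-2-[(2R,3S)-3-methyloxolan-2-yl]-2-[(triethylsilyl)oxy]propan-1-ol
Conditions: H2 (1 atm), Pd(OH)2/C, EtOAc, rt
Reagents that add atoms: none
Why: Hydrogenolysis of the benzyl ether over palladium, with no alkene present and the tertiary silyl ether stable in ethyl acetate.

Step 11
Reactants: 12 (2R)-2-[(2R,3S)-3-methyloxolan-2-yl]-2-[(triethylsilyl)oxy]propan-1-ol
Product: 13 (2S)-2-[(2R,3S)-3-methyloxolan-2-yl]-2-[(triethylsilyl)oxy]propanal
Conditions: Dess–Martin periodinane, CH2Cl2, 0 °C → rt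
Reagents that add atoms: none
Why: Dess–Martin oxidation of the primary alcohol gives an aldehyde without α-hydrogen, which cannot epimerise (the descriptor changes only through ligand priority).

Step 12
Reactants: 13 (2S)-2-[(2R,3S)-3-methyloxolan-2-yl]-2-[(triethylsilyl)oxy]propanal; 14 iodoform
Product: 15 triethyl{[(2R,3E)-4-iodo-2-[(2R,3S)-3-methyloxolan-2-yl]but-3-en-2-yl]oxy}silane
Conditions: CrCl2 (6 equiv), THF/1,4-dioxane, 0 °C → rt
Reagents that add atoms: none
Why: Takai olefination, in which the geminal dichromium species from iodoform adds to the aldehyde and elimination from the hindered adduct should give the E-iodoalkene.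

Step 13
Reactants: 15 triethyl{[(2R,3E)-4-iodo-2-[(2R,3S)-3-methyloxolan-2-yl]but-3-en-2-yl]oxy}silane; 16 ethynyl(trimethyl)silane
Product: 17 triethyl{[(2R,3E)-2-[(2R,3S)-3-methyloxolan-2-yl]-6-(trimethylsilyl)hex-3-en-5-yn-2-yl]oxy}silane
Conditions: Pd(PPh3)2Cl2 (3 mol %), CuI (6 mol %), Et3N, THF, rt
Reagents that add atoms: none
Why: Sonogashira coupling of an alkenyl iodide, which proceeds with retention of the alkene geometry.

Step 14
Reactants: 17 triethyl{[(2R,3E)-2-[(2R,3S)-3-methyloxolan-2-yl]-6-(trimethylsilyl)hex-3-en-5-yn-2-yl]oxy}silane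
Product: 18 (2R,3E)-2-[(2R,3S)-3-methyloxolan-2-yl]hex-3-en-5-yn-2-ol
Conditions: Bu4NF (2.5 equiv), THF, 0 °C → rt
Reagents that add atoms: none
Why: Fluoride cleaves both the alkynyl C–Si bond and the tertiary O–Si bond, so the coupling partner carries no protecting group.

**Ring-B fragment**

Step 15
Reactants: 19 (2E)-but-2-en-1-ol
Product: 20 [(2S,3S)-3-methyloxiran-2-yl]methanol
Conditions: Ti(OiPr)4 (5 mol %), diisopropyl L-(+)-tartrate (6 mol %), tBuOOH, 4 Å molecular sieves, CH2Cl2, −20 °C
Reagents that add atoms: tert-butyl hydroperoxide, CC(C)(C)OO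
Why: Katsuki–Sharpless asymmetric epoxidation, which with L-(+)-tartrate converts an E-allylic alcohol into the (2S,3S)-epoxide and so fixes the later C8a centre.

Step 16
Reactants: 20 [(2S,3S)-3-methyloxiran-2-yl]methanol; 21 vinylmagnesium bromide
Product: 22 (2R,3S)-2-ethenylbutane-1,3-diol
Conditions: CH2=CHMgBr (3 equiv), CuI (10 mol %), THF, −30 → 0 °C
Reagents that add atoms: none
Why: Copper-catalysed Grignard opening of a 2,3-epoxy alcohol, in which the magnesium alkoxide should direct the vinyl group to C2 with inversion (1,3-diol, future C8a set as 2R), the C3 carbinol being oxidised later.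

Step 17
Reactants: 22 (2R,3S)-2-ethenylbutane-1,3-diol; 23 2-methylprop-2-enoyl chloride
Product: 24 (2R,3S)-2-ethenyl-3-hydroxybutyl 2-methylprop-2-enoate
Conditions: 2,4,6-collidine, CH2Cl2, −78 °C
Reagents that add atoms: none
Why: Acylation with an acid chloride and a hindered pyridine base at low temperature should be selective for the primary over the secondary hydroxyl.

Step 18
Reactants: 24 (2R,3S)-2-ethenyl-3-hydroxybutyl 2-methylprop-2-enoate
Product: 25 (2R,3S)-3-[(tert-butyldimethylsilyl)oxy]-2-ethenylbutyl 2-methylprop-2-enoate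
Conditions: tBuMe2SiCl, imidazole, DMF, rt
Reagents that add atoms: tert-butyl(chloro)dimethylsilane, CC(C)(C)[Si](C)(C)Cl
Why: Standard silylation of the secondary alcohol, which must stay distinct from the diol made in step 20.

Step 19
Reactants: 25 (2R,3S)-3-[(tert-butyldimethylsilyl)oxy]-2-ethenylbutyl 2-methylprop-2-enoate
Product: 26 (5R)-5-[(1S)-1-[(tert-butyldimethylsilyl)oxy]ethyl]-3-methyl-5,6-dihydro-2H-pyran-2-one
Conditions: second-generation Grubbs catalyst (5 mol %), toluene (0.005 M), 80 °C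
Reagents that add atoms: none
Why: Ring-closing metathesis between the vinyl group and the methacrylate gives the six-membered α-methyl enoate lactone with loss of ethene.

Step 20
Reactants: 26 (5R)-5-[(1S)-1-[(tert-butyldimethylsilyl)oxy]ethyl]-3-methyl-5,6-dihydro-2H-pyran-2-one
Product: 27 (3R,4R,5S)-5-[(1S)-1-[(tert-butyldimethylsilyl)oxy]ethyl]-3,4-dihydroxy-3-methyloxan-2-one
Conditions: OsO4 (5 mol %), N-methylmorpholine N-oxide, acetone/H2O, rt
Reagents that add atoms: osmium tetroxide, O=[Os](=O)(=O)=O; N-methylmorpholine N-oxide, C[N+]1([O-])CCOCC1; water, O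
Why: Osmium tetroxide dihydroxylation (Upjohn conditions) is a syn addition that should occur on the lactone face anti to the branched C5 substituent, which sets C7 and C8 as the cis-diol trans to the C4a carbon and hence cis to C1.

Step 21
Reactants: 27 (3R,4R,5S)-5-[(1S)-1-[(tert-butyldimethylsilyl)oxy]ethyl]-3,4-dihydroxy-3-methyloxan-2-one
Product: 28 (3R,4R,5S)-5-[(1S)-1-[(tert-butyldimethylsilyl)oxy]ethyl]-3,4-(isopropylidenedioxy)-3-methyloxan-2-one
Conditions: 2,2-dimethoxypropane, pyridinium p-toluenesulfonate (cat.), CH2Cl2, rt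
Reagents that add atoms: 2,2-dimethoxypropane, COC(C)(C)OC
Why: Acid-catalysed ketal exchange gives the cis-fused dioxolane of the 1,2-diol and so protects both hydroxyls against the base of step 24.

Step 22
Reactants: 28 (3R,4R,5S)-5-[(1S)-1-[(tert-butyldimethylsilyl)oxy]ethyl]-3,4-(isopropylidenedioxy)-3-methyloxan-2-one
Product: 29 (3R,4R,5R)-5-[(1S)-1-hydroxyethyl]-3,4-(isopropylidenedioxy)-3-methyloxan-2-one
Conditions: HF·pyridine, pyridine, THF, 0 °C → rt
Reagents that add atoms: none
Why: Buffered hydrogen fluoride cleaves the secondary silyl ether without forming an alkoxide, so the lactone should not transacylate and the acetonide stays.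

Step 23
Reactants: 29 (3R,4R,5R)-5-[(1S)-1-hydroxyethyl]-3,4-(isopropylidenedioxy)-3-methyloxan-2-one
Product: 30 (3R,4R,5S)-5-acetyl-3,4-(isopropylidenedioxy)-3-methyloxan-2-one
Conditions: Dess–Martin periodinane, CH2Cl2, 0 °C → rt
Reagents that add atoms: none
Why: Dess–Martin oxidation gives the methyl ketone under neutral conditions that should neither epimerise the now acidic C8a–H nor eliminate the β-oxygen.

Step 24
Reactants: 30 (3R,4R,5S)-5-acetyl-3,4-(isopropylidenedioxy)-3-methyloxan-2-one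
Product: 31 (4R,5R,6S)-6-(hydroxymethyl)-4,5-(isopropylidenedioxy)-4-methylcyclohexane-1,3-dione
Conditions: LiN(SiMe3)2 (2.5 equiv), THF, −78 → −20 °C; then AcOH
Reagents that add atoms: none
Why: Intramolecular Claisen (Dieckmann-type) condensation, in which the kinetic lithium enolate of the methyl group attacks the lactone carbonyl through a bicyclo[2.2.2] tetrahedral intermediate whose collapse expels the C1 alkoxide and leaves the 1,3-dione as its stabilised enolate, which drives the reaction and shields C8a from epimerisation.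

Step 25
Reactants: 31 (4R,5R,6S)-6-(hydroxymethyl)-4,5-(isopropylidenedioxy)-4-methylcyclohexane-1,3-dione
Product: 33 (4R,5R,6S)-6-{[(tert-butyldimethylsilyl)oxy]methyl}-4,5-(isopropylidenedioxy)-4-methylcyclohexane-1,3-dione, via O-silyl enol ether 32 (not isolated)
Conditions: tBuMe2SiCl (2.2 equiv), imidazole, DMF, 0 °C; aqueous citric acid work-up
Reagents that add atoms: tert-butyl(chloro)dimethylsilane, CC(C)(C)[Si](C)(C)Cl
Why: Silylation of the primary alcohol, in which the dione enol is silylated as well but this vinylogous silyl ester is hydrolysed by the mildly acidic work-up.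

Step 26
Reactants: 33 (4R,5R,6S)-6-{[(tert-butyldimethylsilyl)oxy]methyl}-4,5-(isopropylidenedioxy)-4-methylcyclohexane-1,3-dione
Product: 34 (4S,5R,6R)-4-{[(tert-butyldimethylsilyl)oxy]methyl}-2-chloro-3-hydroxy-5,6-(isopropylidenedioxy)-6-methylcyclohex-2-en-1-one
Conditions: N-chlorosuccinimide (1.0 equiv), CH2Cl2, 0 °C
Reagents that add atoms: N-chlorosuccinimide, O=C1CCC(=O)N1Cl
Why: Electrophilic chlorination of a 1,3-dione enol occurs at C5, the carbon between the two carbonyl groups.

Step 27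
Reactants: 34 (4S,5R,6R)-4-{[(tert-butyldimethylsilyl)oxy]methyl}-2-chloro-3-hydroxy-5,6-(isopropylidenedioxy)-6-methylcyclohex-2-en-1-one
Product: 35 (4R,5R,6S)-6-{[(tert-butyldimethylsilyl)oxy]methyl}-2-chloro-4,5-(isopropylidenedioxy)-4-methyl-3-oxocyclohex-1-en-1-yl trifluoromethanesulfonate
Conditions: Tf2O (1.1 equiv), Et3N, CH2Cl2, −78 °C
Reagents that add atoms: trifluoromethanesulfonic anhydride, O=S(=O)(OS(=O)(=O)C(F)(F)F)C(F)(F)F
Why: O-Sulfonylation of the dione enolate, in which the oxygen on C4a (next to the tertiary C8a) is less hindered than the oxygen on C6 (next to the quaternary C7), so the vinylogous triflate should form with C6 kept as the ketone.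

Step 28
Reactants: 35 (4R,5R,6S)-6-{[(tert-butyldimethylsilyl)oxy]methyl}-2-chloro-4,5-(isopropylidenedioxy)-4-methyl-3-oxocyclohex-1-en-1-yl trifluoromethanesulfonate
Product: 36 (4R,5R,6S)-2-chloro-4,5-dihydroxy-6-(hydroxymethyl)-4-methyl-3-oxocyclohex-1-en-1-yl trifluoromethanesulfonate
Conditions: CF3CO2H/H2O (9:1), 0 °C
Reagents that add atoms: none
Why: Aqueous acid hydrolysis of the acetonide and the primary silyl ether is placed here, where no acid-labile allylic alcohol or enol ether is present and the alkenyl triflate, which does not ionise, should survive.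

**Union and ring A**

Step 29
Reactants: 36 (4R,5R,6S)-2-chloro-4,5-dihydroxy-6-(hydroxymethyl)-4-methyl-3-oxocyclohex-1-en-1-yl trifluoromethanesulfonate; 18 (2R,3E)-2-[(2R,3S)-3-methyloxolan-2-yl]hex-3-en-5-yn-2-ol
Product: 37 (4S,5R,6R)-2-chloro-5,6-dihydroxy-3-[(3E,5R)-5-hydroxy-5-[(2R,3S)-3-methyloxolan-2-yl]hex-3-en-1-yn-1-yl]-4-(hydroxymethyl)-6-methylcyclohex-2-en-1-one
Conditions: Pd(PPh3)4 (5 mol %), CuI (10 mol %), iPr2NEt, degassed THF, 0 °C → rt
Reagents that add atoms: none
Why: Sonogashira coupling, in which zerovalent palladium inserts into the activated C–OTf bond much faster than into the C5–Cl bond and free hydroxyl groups are tolerated.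

Step 30
Reactants: 37 (4S,5R,6R)-2-chloro-5,6-dihydroxy-3-[(3E,5R)-5-hydroxy-5-[(2R,3S)-3-methyloxolan-2-yl]hex-3-en-1-yn-1-yl]-4-(hydroxymethyl)-6-methylcyclohex-2-en-1-one
Product: 38 target
Conditions: Ph3PAuNTf2 (5 mol %), THF, 0 °C → rt
Reagents that add atoms: none
Why: Gold-catalysed alkyne hydroalkoxylation (cycloisomerisation) in the 6-endo-dig mode, in which the C1 hydroxyl attacks C3 (the alkyne carbon bearing the cation-stabilising alkenyl group and the δ-position of the ynenone) and protodeauration at C4 gives the dienol ether without touching a stereocentre.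

**Compound list**
1 | (2S)-2-methylbutane-1,4-diol | C[C@H](CO)CCO | starting material
2 | (2S)-4-[(tert-butyldiphenylsilyl)oxy]-2-methylbutan-1-ol | C[C@H](CO)CCO[Si](c1ccccc1)(c1ccccc1)C(C)(C)C | intermediate
3 | (2S)-4-[(tert-butyldiphenylsilyl)oxy]-2-methylbutanal | C[C@H](C=O)CCO[Si](c1ccccc1)(c1ccccc1)C(C)(C)C | intermediate
4 | ethyl 2-[bis(2,2,2-trifluoroethoxy)phosphoryl]propanoate | CCOC(=O)C(C)P(=O)(OCC(F)(F)F)OCC(F)(F)F | starting material
5 | ethyl (2Z,4S)-6-[(tert-butyldiphenylsilyl)oxy]-2,4-dimethylhex-2-enoate | CCOC(=O)/C(C)=C\[C@@H](C)CCO[Si](c1ccccc1)(c1ccccc1)C(C)(C)C | intermediate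
6 | (2Z,4S)-6-[(tert-butyldiphenylsilyl)oxy]-2,4-dimethylhex-2-en-1-ol | OC/C(C)=C\[C@@H](C)CCO[Si](c1ccccc1)(c1ccccc1)C(C)(C)C | intermediate
7 | [(2R,3S)-3-[(2S)-4-[(tert-butyldiphenylsilyl)oxy]butan-2-yl]-2-methyloxiran-2-yl]methanol | CC(C)(C)[Si](c1ccccc1)(c1ccccc1)OCC[C@H](C)[C@@H]1O[C@]1(C)CO | intermediate
8 | tert-butyl{[(3S)-3-[(2S,3R)-3-[(benzyloxy)methyl]-3-methyloxiran-2-yl]butyl]oxy}diphenylsilane | CC(C)(C)[Si](c1ccccc1)(c1ccccc1)OCC[C@H](C)[C@@H]1O[C@]1(C)COCc1ccccc1 | intermediate
9 | (3S)-3-[(2S,3R)-3-[(benzyloxy)methyl]-3-methyloxiran-2-yl]butan-1-ol | OCC[C@H](C)[C@@H]1O[C@]1(C)COCc1ccccc1 | intermediate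
10 | (2R)-1-(benzyloxy)-2-[(2R,3S)-3-methyloxolan-2-yl]propan-2-ol | C[C@H]1CCO[C@H]1[C@](C)(O)COCc1ccccc1 | intermediate
11 | {[(2R)-1-(benzyloxy)-2-[(2R,3S)-3-methyloxolan-2-yl]propan-2-yl]oxy}triethylsilane | C[C@H]1CCO[C@H]1[C@](C)(O[Si](CC)(CC)CC)COCc1ccccc1 | intermediate
12 | (2R)-2-[(2R,3S)-3-methyloxolan-2-yl]-2-[(triethylsilyl)oxy]propan-1-ol | C[C@H]1CCO[C@H]1[C@](C)(O[Si](CC)(CC)CC)CO | intermediate
13 | (2S)-2-[(2R,3S)-3-methyloxolan-2-yl]-2-[(triethylsilyl)oxy]propanal | C[C@H]1CCO[C@H]1[C@](C)(O[Si](CC)(CC)CC)C=O | intermediate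
14 | iodoform (triiodomethane) | IC(I)I | starting material
15 | triethyl{[(2R,3E)-4-iodo-2-[(2R,3S)-3-methyloxolan-2-yl]but-3-en-2-yl]oxy}silane | C[C@H]1CCO[C@H]1[C@](C)(O[Si](CC)(CC)CC)/C=C/I | intermediate
16 | ethynyl(trimethyl)silane | C#C[Si](C)(C)C | starting material
17 | triethyl{[(2R,3E)-2-[(2R,3S)-3-methyloxolan-2-yl]-6-(trimethylsilyl)hex-3-en-5-yn-2-yl]oxy}silane | C[C@H]1CCO[C@H]1[C@](C)(O[Si](CC)(CC)CC)/C=C/C#C[Si](C)(C)C | intermediate
18 | (2R,3E)-2-[(2R,3S)-3-methyloxolan-2-yl]hex-3-en-5-yn-2-ol | C[C@H]1CCO[C@H]1[C@](C)(O)/C=C/C#C | intermediate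
19 | (2E)-but-2-en-1-ol | C/C=C/CO | starting material
20 | [(2S,3S)-3-methyloxiran-2-yl]methanol | C[C@@H]1O[C@H]1CO | intermediate
21 | vinylmagnesium bromide | C=C[Mg]Br | starting material
22 | (2R,3S)-2-ethenylbutane-1,3-diol | C=C[C@@H]([C@H](C)O)CO | intermediate
23 | 2-methylprop-2-enoyl chloride | CC(=C)C(Cl)=O | starting material
24 | (2R,3S)-2-ethenyl-3-hydroxybutyl 2-methylprop-2-enoate | C=C[C@@H]([C@H](C)O)COC(=O)C(C)=C | intermediate
25 | (2R,3S)-3-[(tert-butyldimethylsilyl)oxy]-2-ethenylbutyl 2-methylprop-2-enoate | C=C[C@@H]([C@H](C)O[Si](C)(C)C(C)(C)C)COC(=O)C(C)=C | intermediate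
26 | (5R)-5-[(1S)-1-[(tert-butyldimethylsilyl)oxy]ethyl]-3-methyl-5,6-dihydro-2H-pyran-2-one | CC1=C[C@@H]([C@H](C)O[Si](C)(C)C(C)(C)C)COC1=O | intermediate
27 | (3R,4R,5S)-5-[(1S)-1-[(tert-butyldimethylsilyl)oxy]ethyl]-3,4-dihydroxy-3-methyloxan-2-one | C[C@@]1(O)[C@H](O)[C@@H]([C@H](C)O[Si](C)(C)C(C)(C)C)COC1=O | intermediate
28 | (3R,4R,5S)-5-[(1S)-1-[(tert-butyldimethylsilyl)oxy]ethyl]-3,4-(isopropylidenedioxy)-3-methyloxan-2-one | C[C@@]12OC(C)(C)O[C@@H]1[C@@H]([C@H](C)O[Si](C)(C)C(C)(C)C)COC2=O | intermediate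
29 | (3R,4R,5R)-5-[(1S)-1-hydroxyethyl]-3,4-(isopropylidenedioxy)-3-methyloxan-2-one | C[C@@]12OC(C)(C)O[C@@H]1[C@@H]([C@H](C)O)COC2=O | intermediate
30 | (3R,4R,5S)-5-acetyl-3,4-(isopropylidenedioxy)-3-methyloxan-2-one | C[C@@]12OC(C)(C)O[C@@H]1[C@@H](C(C)=O)COC2=O | intermediate
31 | (4R,5R,6S)-6-(hydroxymethyl)-4,5-(isopropylidenedioxy)-4-methylcyclohexane-1,3-dione | O=C1CC(=O)[C@]2(C)OC(C)(C)O[C@@H]2[C@@H]1CO | intermediate
32 | O-silyl enol ether of 33 (silyl on the C4a oxygen, bis-silyl compound) | CC(C)(C)[Si](C)(C)OC1=CC(=O)[C@]2(C)OC(C)(C)O[C@@H]2[C@@H]1CO[Si](C)(C)C(C)(C)C | intermediate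
33 | (4R,5R,6S)-6-{[(tert-butyldimethylsilyl)oxy]methyl}-4,5-(isopropylidenedioxy)-4-methylcyclohexane-1,3-dione | O=C1CC(=O)[C@]2(C)OC(C)(C)O[C@@H]2[C@@H]1CO[Si](C)(C)C(C)(C)C | intermediate
34 | (4S,5R,6R)-4-{[(tert-butyldimethylsilyl)oxy]methyl}-2-chloro-3-hydroxy-5,6-(isopropylidenedioxy)-6-methylcyclohex-2-en-1-one | OC1=C(Cl)C(=O)[C@]2(C)OC(C)(C)O[C@@H]2[C@@H]1CO[Si](C)(C)C(C)(C)C | intermediate
35 | (4R,5R,6S)-6-{[(tert-butyldimethylsilyl)oxy]methyl}-2-chloro-4,5-(isopropylidenedioxy)-4-methyl-3-oxocyclohex-1-en-1-yl trifluoromethanesulfonate | FC(F)(F)S(=O)(=O)OC1=C(Cl)C(=O)[C@]2(C)OC(C)(C)O[C@@H]2[C@@H]1CO[Si](C)(C)C(C)(C)C | intermediate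
36 | (4R,5R,6S)-2-chloro-4,5-dihydroxy-6-(hydroxymethyl)-4-methyl-3-oxocyclohex-1-en-1-yl trifluoromethanesulfonate | FC(F)(F)S(=O)(=O)OC1=C(Cl)C(=O)[C@](C)(O)[C@H](O)[C@@H]1CO | intermediate
37 | (4S,5R,6R)-2-chloro-5,6-dihydroxy-3-[(3E,5R)-5-hydroxy-5-[(2R,3S)-3-methyloxolan-2-yl]hex-3-en-1-yn-1-yl]-4-(hydroxymethyl)-6-methylcyclohex-2-en-1-one | C[C@H]1CCO[C@H]1[C@](C)(O)/C=C/C#CC1=C(Cl)C(=O)[C@](C)(O)[C@H](O)[C@@H]1CO | intermediate
38 | (7R,8R,8aS)-5-chloro-7,8-dihydroxy-3-[(1E,3R)-3-hydroxy-3-[(2R,3S)-3-methyloxolan-2-yl]but-1-en-1-yl]-7-methyl-1,7,8,8a-tetrahydro-6H-isochromen-6-one | C[C@H]1CCO[C@H]1[C@](C)(O)/C=C/C1=CC2=C(Cl)C(=O)[C@](C)(O)[C@H](O)[C@@H]2CO1 | target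

**Totals**
Total step count: 30.
Longest linear sequence: 16 steps (steps 1–14, then 29 and 30; the ring-B branch, steps 15–28 plus 29 and 30, is equally long).

**Three steps most likely to fail**

Step 24. The base may deprotonate C8a instead of the methyl group, which would epimerise C8a or eliminate the C8 oxygen, and the transannular acyl transfer may revert before the dione enolate forms. Fallback by known chemistry, setting out from 29: the lactone is opened with MeNH(OMe)·HCl and AlMe3 (CH2Cl2, 0 °C) to the hydroxy Weinreb amide F1. Its primary hydroxyl is silylated selectively (tBuMe2SiCl, imidazole, 0 °C) to give the silyl ether F2, and Dess–Martin oxidation gives the keto amide F3. LiN(SiMe3)2 (THF, −78 °C) then acylates the methyl ketone enolate with the open-chain amide (6-exo-trig); the chelated tetrahedral adduct breaks down only on work-up. The route is rejoined at 33, and steps 23–25 are skipped.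

Step 5. The Z-alkene with allylic branching may turn over slowly, and facial selectivity may erode because the reagent works against a mild substrate bias. Fallback, setting out from 6: benzylation (NaH, BnBr) gives the Z-allylic benzyl ether F4. Shi epoxidation (Oxone, K2CO3, MeCN/dimethoxymethane/water, 0 °C) with the L-sorbose-derived enantiomer of the fructose-based chiral ketone, chosen by the spiro transition-state model for this trisubstituted alkene, should then give the epoxide directly as 8. Facial control then no longer depends on a titanium-bound hydroxyl.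

Step 30. Closure may compete in the 5-exo-dig mode at C4, or the Lewis-acidic catalyst may ionise the tertiary allylic alcohol. Fallback, setting out from 37: diethylamine (THF, rt) adds in a 1,6-sense to C3 to give the dienaminone F5. On treatment with acetic acid the C1 hydroxyl should displace diethylamine by addition–elimination at C3, which closes ring A and gives 38.

**Further compounds**
F1 | step 24 | (4R,5R)-5-[(2R,3S)-1,3-dihydroxybutan-2-yl]-N-methoxy-N,2,2,4-tetramethyl-1,3-dioxolane-4-carboxamide | CON(C)C(=O)[C@]1(C)OC(C)(C)O[C@@H]1[C@@H]([C@H](C)O)CO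
F2 | step 24 | (4R,5R)-5-[(2R,3S)-1-[(tert-butyldimethylsilyl)oxy]-3-hydroxybutan-2-yl]-N-methoxy-N,2,2,4-tetramethyl-1,3-dioxolane-4-carboxamide | CON(C)C(=O)[C@]1(C)OC(C)(C)O[C@@H]1[C@@H]([C@H](C)O)CO[Si](C)(C)C(C)(C)C
F3 | step 24 | (4R,5R)-5-[(2S)-1-[(tert-butyldimethylsilyl)oxy]-3-oxobutan-2-yl]-N-methoxy-N,2,2,4-tetramethyl-1,3-dioxolane-4-carboxamide | CON(C)C(=O)[C@]1(C)OC(C)(C)O[C@@H]1[C@@H](C(C)=O)CO[Si](C)(C)C(C)(C)C
F4 | step 5 | tert-butyl{[(3S,4Z)-6-(benzyloxy)-3,5-dimethylhex-4-en-1-yl]oxy}diphenylsilane | c1ccccc1COC/C(C)=C\[C@@H](C)CCO[Si](c1ccccc1)(c1ccccc1)C(C)(C)C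
F5 | step 30 | (4S,5R,6R)-2-chloro-3-[(3E,5R)-2-(diethylamino)-5-hydroxy-5-[(2R,3S)-3-methyloxolan-2-yl]hexa-1,3-dien-1-yl]-5,6-dihydroxy-4-(hydroxymethyl)-6-methylcyclohex-2-en-1-one | C[C@H]1CCO[C@H]1[C@](C)(O)/C=C/C(N(CC)CC)=CC1=C(Cl)C(=O)[C@](C)(O)[C@H](O)[C@@H]1CO
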